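## Retrosynthetic overview
1. Target 15 comes from Br2 addition and Et3N dehydrobromination on the 3-substituted 5-methylene-butenolide 14. This installs C4–Br and the exocyclic =CHBr last.
2. The only ring, the butenolide, is formed by acid-catalysed enol-lactonisation of the 2-substituted levulinic acid 12 to give 13.
3. Acid 12 comes from Wacker oxidation of an α-allyl β-acetoxy ester, which comes from Fráter–Seebach allylation of a β-hydroxy ester.
4. The carbinol stereocentre is set by Ru-BINAP hydrogenation of the achiral β-keto ester 5. A lipase transacetylation then upgrades the ee and installs the acetate of the target.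
5. Keto ester 5 is made from Meldrum's acid, butyryl chloride and tert-butanol.

Assumption (one line): the exocyclic bromoalkene is taken with the geometry written in the target SMILES (Br on the same side as C4–Br). The C3 epimer in 8 and 10–13 is irrelevant because that carbon becomes sp2 in 14.

## Route

**Step 1**
Reactants: 1 (Meldrum's acid), 2 (butyryl chloride)
Product: 3 (5-butanoyl Meldrum's acid)
Conditions: pyridine, CH2Cl2, 0 °C → rt
Reagents that add atoms: butyryl chloride, CCCC(=O)Cl
Why: C-acylation of the highly acidic Meldrum's acid by an acid chloride (pyridine as base) gives the acyl derivative 3 cleanly.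

**Step 2**
Reactants: 3, 4 (tert-butanol)
Product: 5 (tert-butyl 3-oxohexanoate)
Conditions: t-BuOH, reflux
Reagents that add atoms: tert-butanol, CC(C)(C)O
Why: Thermolysis of acyl Meldrum's acid expels acetone and CO2 to give an acylketene, which tert-butanol traps as the β-keto tert-butyl ester.

**Step 3**
Reactants: 5
Product: 6 (tert-butyl (R)-3-hydroxyhexanoate)
Conditions: RuCl2[(R)-BINAP] (0.2 mol%), H2 (50 atm), MeOH, 50 °C
Reagents that add atoms: none (H2 only)
Why: Noyori asymmetric hydrogenation of a β-keto ester proceeds through a BINAP–Ru chelate of the keto ester, and the (R)-ligand delivers hydride to one face to give the (R)-alcohol in about 98% ee. This sets the only stereocentre of the target.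

**Step 4**
Reactants: 6, 7 (allyl bromide)
Product: 8 (tert-butyl (3R)-2-allyl-3-hydroxyhexanoate, anti-major α-epimer mixture)
Conditions: LDA (2.3 equiv), THF, –78 → 0 °C; then allyl bromide, DMPU, –78 → –20 °C
Reagents that add atoms: allyl bromide, C=CCBr
Why: Fráter–Seebach alkylation of the alkoxide/ester dianion occurs at the α-carbon through a chelated intermediate. The carbinol centre is untouched, and the new α-centre is destroyed later.

**Step 5**
Reactants: 8, 9 (vinyl acetate)
Product: 10 (tert-butyl (3R)-3-acetoxy-2-allylhexanoate)
Conditions: Novozym 435 (Candida antarctica lipase B, a hydrolase), vinyl acetate, MTBE, 35 °C; the unreacted (S)-alcohol is removed by silica gel chromatography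
Reagents that add atoms: vinyl acetate, C=COC(C)=O
Why: Lipase-catalysed enantioselective transesterification (Kazlauskas rule) acetylates the (R)-carbinol fast and the (S)-carbinol slowly. This upgrades the ee to above 99% and installs the acetate of the target under neutral conditions.

**Step 6**
Reactants: 10
Product: 11 (tert-butyl (3R)-3-acetoxy-2-(2-oxopropyl)hexanoate)
Conditions: PdCl2 (10 mol%), CuCl, O2 (1 atm), DMF/H2O (7:1), 25 °C
Reagents that add atoms: water, O
Why: Wacker–Tsuji oxidation converts the terminal alkene Markovnikov-selectively to the methyl ketone. The mildly acidic, non-basic medium leaves the β-acetoxy ester intact.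

**Step 7**
Reactants: 11
Product: 12 ((3R)-3-acetoxy-2-(2-oxopropyl)hexanoic acid)
Conditions: TFA, CH2Cl2, rt
Reagents that add atoms: none
Why: Acidolysis of the tert-butyl ester by E1 loss of isobutylene needs no base, so the β-acetoxy group cannot undergo E1cB elimination.

**Step 8**
Reactants: 12
Product: 13 (3-[(1R)-1-acetoxybutyl]-5-methylfuran-2(3H)-one, C3 epimeric)
Conditions: Ac2O, cat. TsOH·H2O, 60 °C
Reagents that add atoms: none
Why: The γ-keto acid undergoes acid-catalysed enol-lactonisation (cyclodehydration, Ac2O as water scavenger) to give the angelica-lactone-type enol lactone, the only ring formation.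

**Step 9**
Reactants: 13
Product: 14 (3-[(1R)-1-acetoxybutyl]-5-methylidenefuran-2(5H)-one, used crude with BHT)
Conditions: Br2 (1.0 equiv), CH2Cl2, –20 °C; then Et3N (2.5 equiv), –20 → 0 °C
Reagents that add atoms: none (the bromine is lost again as HBr)
Why: Br+ adds to C4 of the enol ether, and the oxocarbenium loses H+ from the methyl group to give the 4-bromo-5-methylene lactone. Et3N then removes the acidic C3–H and allylic bromide is lost by E1cB/E2, so the C3=C4 butenolide forms with the carbinol untouched.

**Step 10**
Reactants: 14
Product: 15 (acetoxyfimbrolide)
Conditions: Br2 (2.2 equiv), CH2Cl2, 0 °C → rt; then Et3N (3 equiv), 0 °C; silica gel chromatography or HPLC to isolate the isomer matching the target geometry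
Reagents that add atoms: bromine, BrBr
Why: The first Br2 adds to the exocyclic enol-ether alkene, and loss of HBr through the C5 oxocarbenium gives the 5-(bromomethylene)butenolide. The second Br2 adds across C3=C4, and Et3N-mediated HBr elimination (C4–H, C3–Br) restores the butenolide with C4–Br. The exocyclic alkene forms as an E/Z mixture, and the isomer drawn in the target is isolated chromatographically.

## Compound list
1 | Meldrum's acid | CC1(C)OC(=O)CC(=O)O1 | starting material
2 | butyryl chloride | CCCC(=O)Cl | starting material
3 | 5-butanoyl Meldrum's acid | CCCC(=O)C1C(=O)OC(C)(C)OC1=O | intermediate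
4 | tert-butanol | CC(C)(C)O | starting material
5 | tert-butyl 3-oxohexanoate | CCCC(=O)CC(=O)OC(C)(C)C | intermediate
6 | tert-butyl (R)-3-hydroxyhexanoate | CCC[C@@H](O)CC(=O)OC(C)(C)C | intermediate
7 | allyl bromide | C=CCBr | starting material
8 | tert-butyl (3R)-2-allyl-3-hydroxyhexanoate (α-epimer mixture) | CCC[C@@H](O)C(CC=C)C(=O)OC(C)(C)C | intermediate
9 | vinyl acetate | C=COC(C)=O | starting material
10 | tert-butyl (3R)-3-acetoxy-2-allylhexanoate | CCC[C@@H](OC(C)=O)C(CC=C)C(=O)OC(C)(C)C | intermediate
11 | tert-butyl (3R)-3-acetoxy-2-(2-oxopropyl)hexanoate | CCC[C@@H](OC(C)=O)C(CC(C)=O)C(=O)OC(C)(C)C | intermediate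
12 | (3R)-3-acetoxy-2-(2-oxopropyl)hexanoic acid | CCC[C@@H](OC(C)=O)C(CC(C)=O)C(=O)O | intermediate
13 | 3-[(1R)-1-acetoxybutyl]-5-methylfuran-2(3H)-one | CCC[C@@H](OC(C)=O)C1C=C(C)OC1=O | intermediate
14 | 3-[(1R)-1-acetoxybutyl]-5-methylidenefuran-2(5H)-one | CCC[C@@H](OC(C)=O)C1=CC(=C)OC1=O | intermediate
15 | acetoxyfimbrolide | CCC[C@@H](OC(C)=O)C1=C(Br)/C(=C\Br)OC1=O | target

## Summary
Total steps: 10. Longest linear sequence: 10 steps (1 → 3 → 5 → 6 → 8 → 10 → 11 → 12 → 13 → 14 → 15).

Three steps most likely to fail:
1. **Step 10** (double bromination and elimination). The E/Z ratio and yield are uncertain, and the β-acetoxy group could be lost by E1cB.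
   Fallback: run the same enol-lactonisation/bromination sequence on the 3-butanoyl analogue, which has no leaving group. Make it from 5 and bromoacetone, then reduce the ketone enantioselectively with a ketoreductase or the enantiomer of CBS that leads to the (R)-alcohol, and acetylate.
2. **Step 9** (Br2, then Et3N). The 5-methylene butenolide is a reactive protoanemonin analogue that can polymerise, and the C3–H/OAc pair can eliminate.
   Fallback: change the order and avoid this intermediate by α,α′-brominating the keto acid 12 (or the corresponding acid bearing a silyl-protected carbinol) first. Then cyclise with acid, and install the C4–Br and exocyclic bromide by controlled HBr elimination of the polybrominated lactone.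
3. **Step 5** (lipase acetylation of the hindered α-branched alcohol). Rate or selectivity may be insufficient.
   Fallback: replace Steps 3 and 5 with a ketoreductase (NADPH/GDH) reduction of 5 to the (R)-alcohol (>99% ee), then acetylate chemically (Ac2O, DMAP) after the Wacker step.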